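**Plan**
Chain numbering: the vinyl CH2 is C1, the ester-bearing carbon C3, the diyne C4–C7, the methylene C8, the oxirane carbons C9 and C10, the heptyl tail C11–C17.
Cuts, in retrosynthetic order: the ester O–C(=O) bond (linoleic acid); C3–C4 (diynylzinc + acrolein); C11–C12 and O–C9 together (hexyl nucleophile + epoxy mesylate); C5–C6 (bromoalkyne coupling); C6≡C7 (one-carbon homologation of an aldehyde).
Enabling feature: the run C7–C8–C9–C10–C11 (alkyne carbon, methylene, the two carbons of the only ring, the first plain CH2 of the heptyl tail) has the carbon and oxygen pattern of C1–C5 of 2-deoxy-D-ribose. The ring is a trans oxirane, which is what an erythro diol gives after a single inversion.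
Forward: the sugar is extended to the silyl-capped diyne and an oxirane is closed at C10–C11. This ring is then moved to C9–C10 in the operation that attaches the hexyl chain, and acrolein and linoleic acid are joined last.
Stereochemistry: 10R is sugar C4, untouched throughout. 9R is sugar C3 (S), inverted once in the key step. 3S comes from a chiral dinuclear zinc catalyst, and both Z alkenes arrive with linoleic acid.

Key step: step 7

Assumption: the (R,R)-ligand in step 9 is taken to deliver the diynyl group to the Re face of acrolein (this face gives 3S). The sense should be confirmed on 15 by MTPA ester analysis, and the equally available (S,S)-ligand is used if it proves opposite.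

**Step 1**
Reactants: 1 2-deoxy-D-ribose
Product: 2 (2R,3S)-hex-5-yne-1,2,3-triol
Conditions: dimethyl (1-diazo-2-oxopropyl)phosphonate, K2CO3, MeOH, rt → 65 °C
Reagents that add atoms: dimethyl (1-diazo-2-oxopropyl)phosphonate, CC(=O)C(=[N+]=[N-])P(=O)(OC)OC
Why: Seyferth–Gilbert homologation in the Ohira–Bestmann variant: the diazomethylphosphonate anion released by methanolysis traps the small equilibrium share of open-chain aldehyde, so that sugar C1 becomes alkyne carbon C7 and the two carbinol centres are not touched.

**Step 2**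
Reactants: 2 (2R,3S)-hex-5-yne-1,2,3-triol
Product: 3 (1S)-1-[(4R)-2,2-dimethyl-1,3-dioxolan-4-yl]but-3-yn-1-ol
Conditions: 2,2-dimethoxypropane, p-TsOH·H2O (cat.), acetone, rt
Reagents that add atoms: 2,2-dimethoxypropane, COC(C)(C)OC
Why: Acid-catalysed transketalisation under thermodynamic control: the erythro internal diol could only give a strained cis-4,5-disubstituted dioxolane, so the monosubstituted terminal dioxolane should prevail, leave the C9 hydroxyl free, and allow any internal isomer to be re-equilibrated.

**Step 3**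
Reactants: 3 (1S)-1-[(4R)-2,2-dimethyl-1,3-dioxolan-4-yl]but-3-yn-1-ol; 4 (bromoethynyl)triisopropylsilane
Product: 5 (1S)-1-[(4R)-2,2-dimethyl-1,3-dioxolan-4-yl]-6-(triisopropylsilyl)hexa-3,5-diyn-1-ol
Conditions: CuCl (cat.), NH2OH·HCl, n-BuNH2, H2O–Et2O, 0 °C
Reagents that add atoms: none
Why: Cadiot–Chodkiewicz coupling: the copper acetylide of 3 attacks the bromoalkyne to form C5–C6, hydroxylamine keeps the copper monovalent so that homocoupling stays low, and the basic medium spares the acetonide.

**Step 4**
Reactants: 5 (1S)-1-[(4R)-2,2-dimethyl-1,3-dioxolan-4-yl]-6-(triisopropylsilyl)hexa-3,5-diyn-1-ol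
Product: 6 (1S)-1-[(4R)-2,2-dimethyl-1,3-dioxolan-4-yl]-6-(triisopropylsilyl)hexa-3,5-diyn-1-yl methanesulfonate
Conditions: MsCl, Et3N, CH2Cl2, −20 → 0 °C
Reagents that add atoms: methanesulfonyl chloride, CS(=O)(=O)Cl
Why: Sulfonylation of a secondary alcohol leaves the C9–O bond intact, so 9S is kept, and low temperature with short contact time guards against loss of the mesylate towards the acidic C8 hydrogens.

**Step 5**
Reactants: 6 (1S)-1-[(4R)-2,2-dimethyl-1,3-dioxolan-4-yl]-6-(triisopropylsilyl)hexa-3,5-diyn-1-yl methanesulfonate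
Product: 7 (2R,3S)-1,2-dihydroxy-8-(triisopropylsilyl)octa-5,7-diyn-3-yl methanesulfonate
Conditions: AcOH–THF–H2O (3:1:1), 45 °C
Reagents that add atoms: none
Why: Acid-catalysed acetal hydrolysis frees the C10 and C11 hydroxyls, and the secondary mesylate and the silyl-capped diyne are inert to dilute acetic acid.

**Step 6**
Reactants: 7 (2R,3S)-1,2-dihydroxy-8-(triisopropylsilyl)octa-5,7-diyn-3-yl methanesulfonate
Product: 8 (1S)-1-[(2R)-oxiran-2-yl]-6-(triisopropylsilyl)hexa-3,5-diyn-1-yl methanesulfonate
Conditions: PPh3, DIAD, toluene, 0 → 80 °C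
Reagents that add atoms: none
Why: Mitsunobu cyclodehydration of a terminal 1,2-diol: the phosphonium reagent activates the unhindered primary C11 hydroxyl and the C10 oxygen displaces it in a 3-exo-tet closure, so the C10–O bond and 10R are kept while the nearly neutral medium leaves the C9 mesylate in place.

**Step 7**
Reactants: 8 (1S)-1-[(2R)-oxiran-2-yl]-6-(triisopropylsilyl)hexa-3,5-diyn-1-yl methanesulfonate; 9 hexylmagnesium bromide
Product: 11 {5-[(2R,3R)-3-heptyloxiran-2-yl]penta-1,3-diyn-1-yl}triisopropylsilane, via bromomagnesium alkoxide 10 (not isolated)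
Conditions: CuI (10 mol %), THF, −40 → −20 °C; then MeOH, K2CO3, 0 °C → rt, same flask; aq. NH4Cl work-up
Reagents that add atoms: none
Why: Hexylmagnesium bromide and CuI generate a hexyl species of monovalent copper that opens the monosubstituted oxirane of 8 by SN2 attack at the unhindered C11 methylene, which forms C11–C12 and turns C10, still R, into the alkoxide 10. Methanol then destroys the surplus organometallic, and K2CO3 keeps the C10 oxygen nucleophilic enough to expel the C9 mesylate from the rear and form O–C9. The closest known reaction type is the organocuprate opening of a terminal epoxide that bears a vicinal secondary sulfonate, followed by base closure to the transposed internal epoxide, as practised for dialkyloxirane pheromones. The single ring made, the C9–C10 oxirane, closes in the 3-exo-tet mode. C9 is the only centre that changes: backside displacement inverts it from S to R under control of the sugar-derived C9–O orientation, and with the retained 10R this should give the (9R,10R) trans oxirane. Epoxide opening must outrun substitution at the secondary mesylate, carbocupration of the diyne and deprotonation at C8, and this is secured by the strain and accessibility of the terminal oxirane, the bulky silyl cap and the low temperature.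

**Step 8**
Reactants: 11 {5-[(2R,3R)-3-heptyloxiran-2-yl]penta-1,3-diyn-1-yl}triisopropylsilane
Product: 12 (2R,3R)-2-heptyl-3-(penta-2,4-diyn-1-yl)oxirane
Conditions: Bu4NF, AcOH, THF, −20 → 0 °C; used at once as a toluene solution
Reagents that add atoms: none
Why: Fluoride-induced protiodesilylation of an alkynylsilane is fast for a diynyl leaving group, and buffering with acetic acid should prevent base-induced isomerisation at C8 or opening of the oxirane.

**Step 9**
Reactants: 12 (2R,3R)-2-heptyl-3-(penta-2,4-diyn-1-yl)oxirane; 13 acrolein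
Product: 15 (3S)-8-[(2R,3R)-3-heptyloxiran-2-yl]oct-1-ene-4,6-diyn-3-ol, via methylzinc diynylide 14 (not isolated)
Conditions: Zn(CH3)2, (R,R)-ProPhenol [2,6-bis{[(2R)-2-(hydroxydiphenylmethyl)pyrrolidin-1-yl]methyl}-4-methylphenol, 20 mol %], Ph3P=O (40 mol %), toluene, 0 °C; then slow addition of 13, 4 °C; aq. NH4Cl
Reagents that add atoms: none
Why: Catalytic asymmetric alkynylation of an aldehyde by a dinuclear zinc ProPhenol complex: Zn(CH3)2 metalates the acidic diyne C–H to 14, and the chiral pocket holds acrolein on the second zinc and passes the diynyl group to its Re face, which forms C3–C4 and sets 3S without involvement of the remote oxirane centres.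

**Step 10**
Reactants: 15 (3S)-8-[(2R,3R)-3-heptyloxiran-2-yl]oct-1-ene-4,6-diyn-3-ol; 16 linoleic acid
Product: 17 (3S)-8-[(2R,3R)-3-heptyloxiran-2-yl]oct-1-ene-4,6-diyn-3-yl (9Z,12Z)-octadeca-9,12-dienoate
Conditions: EDC·HCl, 4-(dimethylamino)pyridine (cat.), CH2Cl2, argon, 0 °C → rt
Reagents that add atoms: none
Why: Steglich esterification: carbodiimide activation of the acid with acyl transfer by the pyridine catalyst never breaks the C3–O bond, so 3S is retained, and the mild medium spares oxirane, diyne and skipped Z,Z-diene.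

**Compound list**
1 | 2-deoxy-D-ribose, (3S,4R)-3,4,5-trihydroxypentanal, drawn open-chain | O=CC[C@H](O)[C@H](O)CO | starting material
2 | (2R,3S)-hex-5-yne-1,2,3-triol | C#CC[C@H](O)[C@H](O)CO | intermediate
3 | (1S)-1-[(4R)-2,2-dimethyl-1,3-dioxolan-4-yl]but-3-yn-1-ol | C#CC[C@H](O)[C@H]1COC(C)(C)O1 | intermediate
4 | (bromoethynyl)triisopropylsilane | CC(C)[Si](C(C)C)(C(C)C)C#CBr | starting material
5 | (1S)-1-[(4R)-2,2-dimethyl-1,3-dioxolan-4-yl]-6-(triisopropylsilyl)hexa-3,5-diyn-1-ol | CC(C)[Si](C(C)C)(C(C)C)C#CC#CC[C@H](O)[C@H]1COC(C)(C)O1 | intermediate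
6 | (1S)-1-[(4R)-2,2-dimethyl-1,3-dioxolan-4-yl]-6-(triisopropylsilyl)hexa-3,5-diyn-1-yl methanesulfonate | CC(C)[Si](C(C)C)(C(C)C)C#CC#CC[C@H](OS(C)(=O)=O)[C@H]1COC(C)(C)O1 | intermediate
7 | (2R,3S)-1,2-dihydroxy-8-(triisopropylsilyl)octa-5,7-diyn-3-yl methanesulfonate | CC(C)[Si](C(C)C)(C(C)C)C#CC#CC[C@H](OS(C)(=O)=O)[C@H](O)CO | intermediate
8 | (1S)-1-[(2R)-oxiran-2-yl]-6-(triisopropylsilyl)hexa-3,5-diyn-1-yl methanesulfonate (9S,10R in chain numbering) | CC(C)[Si](C(C)C)(C(C)C)C#CC#CC[C@H](OS(C)(=O)=O)[C@H]1CO1 | intermediate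
9 | hexylmagnesium bromide | CCCCCC[Mg]Br | starting material
10 | bromomagnesium alkoxide of (6S,7R)-7-hydroxy-1-(triisopropylsilyl)tetradeca-1,3-diyn-6-yl methanesulfonate | CC(C)[Si](C(C)C)(C(C)C)C#CC#CC[C@H](OS(C)(=O)=O)[C@H](O[Mg]Br)CCCCCCC | intermediate
11 | {5-[(2R,3R)-3-heptyloxiran-2-yl]penta-1,3-diyn-1-yl}triisopropylsilane | CC(C)[Si](C(C)C)(C(C)C)C#CC#CC[C@H]1O[C@@H]1CCCCCCC | intermediate
12 | (2R,3R)-2-heptyl-3-(penta-2,4-diyn-1-yl)oxirane | C#CC#CC[C@H]1O[C@@H]1CCCCCCC | intermediate
13 | acrolein (prop-2-enal) | C=CC=O | starting material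
14 | methyl{5-[(2R,3R)-3-heptyloxiran-2-yl]penta-1,3-diyn-1-yl}zinc | C[Zn]C#CC#CC[C@H]1O[C@@H]1CCCCCCC | intermediate
15 | (3S)-8-[(2R,3R)-3-heptyloxiran-2-yl]oct-1-ene-4,6-diyn-3-ol | C=C[C@H](O)C#CC#CC[C@H]1O[C@@H]1CCCCCCC | intermediate
16 | linoleic acid, (9Z,12Z)-octadeca-9,12-dienoic acid | OC(=O)CCCCCCC/C=C\C/C=C\CCCCC | starting material
17 | (3S)-8-[(2R,3R)-3-heptyloxiran-2-yl]oct-1-ene-4,6-diyn-3-yl (9Z,12Z)-octadeca-9,12-dienoate | C=C[C@@H](C#CC#CC[C@H]1O[C@@H]1CCCCCCC)OC(=O)CCCCCCC/C=C\C/C=C\CCCCC | target

**Total step count:** 10. **Longest linear sequence:** 10 steps, from 1 to 17. Compounds 4, 9, 13 and 16 are bought.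

**Steps most likely to fail**

Step 7. The C8 hydrogens are propargylic to a diyne and lie β to the mesylate, so the basic organometallic or the carbonate may cause elimination across C8–C9. Magnesium bromide may also open the terminal oxirane before the copper reagent does.
The fallback reverses the two events so that the organometallic never meets the mesylate. It sets out from 7. K2CO3 in MeOH at 0 °C lets the C10 oxygen displace the C9 mesylate first, giving the trans epoxy alcohol {(2R,3R)-3-[5-(triisopropylsilyl)penta-2,4-diyn-1-yl]oxiran-2-yl}methanol F1. Treatment with (CF3SO2)2O and 2,6-lutidine in CH2Cl2 at −78 °C converts it into the primary triflate {(2R,3R)-3-[5-(triisopropylsilyl)penta-2,4-diyn-1-yl]oxiran-2-yl}methyl trifluoromethanesulfonate F2, which is used crude. Copper-catalysed alkyl–alkyl coupling of F2 with 9 (CuBr·S(CH3)2 cat., Et2O–THF, −78 → −40 °C) then forms C11–C12 by direct displacement. The fallback rejoins the route at 11.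

Step 6. Three processes may interfere: competing activation of the secondary C10 hydroxyl, which would invert C10; N-alkylation of the reduced azo reagent at C11; and thermal loss of the mesylate during heating.
The fallback replaces the redox dehydration by sulfonate displacement and sets out from 7. Tin-acetal-directed monotosylation (TsCl, Et3N, Bu2SnO cat., CH2Cl2, 0 °C) should mark only the primary hydroxyl, giving (2R,3S)-2-hydroxy-3-[(methylsulfonyl)oxy]-8-(triisopropylsilyl)octa-5,7-diyn-1-yl 4-methylbenzenesulfonate F3. Brief exposure to K2CO3 in MeOH at −10 °C closes the C10 oxygen onto the faster-leaving primary sulfonate. The fallback rejoins the route at 8.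

Step 9. Facial selectivity may be poor with so small an enal, acrolein may polymerise in the presence of the zinc amino alkoxide, and the sense of induction is assumed.
The fallback gives up catalyst control in favour of enzymatic sorting of the C3 epimers and sets out from 12. Deprotonation with n-BuLi in THF at −78 °C and addition of 13 gives the epimer mixture (3RS)-8-[(2R,3R)-3-heptyloxiran-2-yl]oct-1-ene-4,6-diyn-3-ol F4. Lipase from Burkholderia cepacia with vinyl acetate in MTBE at 30 °C should acylate the epimer in which the long diynyl chain acts as the large group and vinyl as the medium group, following the empirical size rule for secondary alcohols. This gives (3R)-8-[(2R,3R)-3-heptyloxiran-2-yl]oct-1-ene-4,6-diyn-3-yl acetate F5. The unreacted 3S alcohol is separated by chromatography, and the fallback rejoins the route at 15.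

**Further compounds**
F1 | step 7 | {(2R,3R)-3-[5-(triisopropylsilyl)penta-2,4-diyn-1-yl]oxiran-2-yl}methanol | CC(C)[Si](C(C)C)(C(C)C)C#CC#CC[C@H]1O[C@@H]1CO
F2 | step 7 | {(2R,3R)-3-[5-(triisopropylsilyl)penta-2,4-diyn-1-yl]oxiran-2-yl}methyl trifluoromethanesulfonate | CC(C)[Si](C(C)C)(C(C)C)C#CC#CC[C@H]1O[C@@H]1COS(=O)(=O)C(F)(F)F
F3 | step 6 | (2R,3S)-2-hydroxy-3-[(methylsulfonyl)oxy]-8-(triisopropylsilyl)octa-5,7-diyn-1-yl 4-methylbenzenesulfonate | CC(C)[Si](C(C)C)(C(C)C)C#CC#CC[C@H](OS(C)(=O)=O)[C@H](O)COS(=O)(=O)c1ccc(C)cc1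
F4 | step 9 | (3RS)-8-[(2R,3R)-3-heptyloxiran-2-yl]oct-1-ene-4,6-diyn-3-ol, mixture of C3 epimers | C=CC(O)C#CC#CC[C@H]1O[C@@H]1CCCCCCC
F5 | step 9 | (3R)-8-[(2R,3R)-3-heptyloxiran-2-yl]oct-1-ene-4,6-diyn-3-yl acetate | C=C[C@@H](OC(C)=O)C#CC#CC[C@H]1O[C@@H]1CCCCCCC
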